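The decalin is treated as a head-to-tail isoprenoid. Ring A (C1–C5, C10) and ring B (C5–C10) are both cut, at C4–C5 and at C9–C10, which leaves an acyclic (E,E)-triene whose C3/C4 end is a 2-methyl-3-oxo ester of (−)-8-phenylmenthol. Manganese triacetate turns C4 into a radical that closes ring A and then, from C10, ring B by the C9–C10 bond; copper diacetate converts the C8 radical into the C8=C17 methylene. One operation thus sets C4, C5, C9 and C10 and uses the 1,5-relationship of the C5=C10 and C8=C9 alkenes. Later steps delete the C3 carbonyl, hydroxylate C7 and grow the diene from a C9 allyl group.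

Key step: step 6

Numbering: labdane numbers are used throughout (decalin C1–C10; C18 methyl and C19 carboxyl on C4; C17 on C8; C20 methyl on C10; side chain C11–C16 on C9).

Assumption: the (−)-8-phenylmenthyl ester is taken to direct the cyclisation to the (4R)-keto ester 9 (the podocarpic acid series), the sense remembered, not checked, for oxidative cyclisations of phenylmenthyl 2-methylacetoacetates; if the sense were opposite, (+)-8-phenylmenthol would replace 1 with nothing else changed.

Step 1
Reactants: 1 (−)-8-phenylmenthol; 2 ethyl 2-methyl-3-oxobutanoate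
Product: 3 (1R,2S,5R)-5-methyl-2-(2-phenylpropan-2-yl)cyclohexyl 2-methyl-3-oxobutanoate (both epimers at the acyl C2)
Conditions: DMAP (0.3 equiv), toluene, reflux, EtOH distilled off
Reagents that add atoms: none
Why: DMAP-catalysed transesterification of a β-keto ester runs through the acylketene and accepts the hindered secondary alcohol; the acyl C2 centre is of no consequence because it later becomes the planar radical carbon.

Step 2
Reactants: 4 geranyl bromide
Product: 5 (4E)-5,9-dimethyldeca-1,4,8-triene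
Conditions: vinylMgBr, CuI (10 mol %), THF, −30 to 0 °C
Reagents that add atoms: vinylmagnesium bromide, C=C[Mg]Br
Why: Copper-catalysed allylic substitution of the primary allylic bromide by the vinyl Grignard reagent should occur at the α-carbon (SN2) with the (E)-alkene retained, giving the skipped triene.

Step 3
Reactants: 5 (4E)-5,9-dimethyldeca-1,4,8-triene
Product: 6 (2E,6E)-2,6-dimethyldeca-2,6,9-trien-1-ol
Conditions: SeO2 (0.3 equiv), t-BuOOH (2.5 equiv), salicylic acid (0.1 equiv), CH2Cl2, 0 °C to rt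
Reagents that add atoms: tert-butyl hydroperoxide, CC(C)(C)OO (terminal oxidant; the oxygen is passed on through SeO2, O=[Se]=O)
Why: Riley allylic oxidation (ene reaction, then [2,3]-sigmatropic shift) should attack the terminal, least hindered trisubstituted alkene at its (E)-methyl group, the usual ω-hydroxylation of polyprenyl chains, giving the (E)-allylic alcohol.

Step 4
Reactants: 6 (2E,6E)-2,6-dimethyldeca-2,6,9-trien-1-ol
Product: 7 (2E,6E)-1-bromo-2,6-dimethyldeca-2,6,9-triene
Conditions: PBr3 (0.4 equiv), Et2O, −10 to 0 °C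
Reagents that add atoms: phosphorus tribromide, BrP(Br)Br
Why: The primary allylic alcohol is converted to the bromide by SN2 displacement of its phosphite ester at low temperature, which keeps the (E)-geometry.

Step 5
Reactants: 3 (−)-8-phenylmenthyl 2-methyl-3-oxobutanoate; 7 (2E,6E)-1-bromo-2,6-dimethyldeca-2,6,9-triene
Product: 8 (1R,2S,5R)-5-methyl-2-(2-phenylpropan-2-yl)cyclohexyl (6E,10E)-2,6,10-trimethyl-3-oxotetradeca-6,10,13-trienoate (both epimers at C2)
Conditions: 3, NaH (1.1 equiv), THF, 0 °C; n-BuLi (1.05 equiv), 0 °C; then 7, 0 °C to rt; aq NH4Cl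
Reagents that add atoms: none
Why: In this acetoacetate dianion alkylation the more basic terminal (γ) carbon is alkylated by the reactive allylic bromide, which joins C1 to C2 and completes the cyclisation substrate.

Step 6
Reactants: 8 (−)-8-phenylmenthyl (6E,10E)-2,6,10-trimethyl-3-oxotetradeca-6,10,13-trienoate
Product: 9 (1R,2S,5R)-5-methyl-2-(2-phenylpropan-2-yl)cyclohexyl (1R,4aR,5S,8aR)-1,4a-dimethyl-6-methylidene-2-oxo-5-(prop-2-en-1-yl)decahydronaphthalene-1-carboxylate (3-oxo, 8(17)-ene, 9β-allyl, 5α-H, 10β-methyl, axial 19-ester)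
Conditions: Mn(OAc)3·2H2O (2.2 equiv), Cu(OAc)2·H2O (1.0 equiv), degassed AcOH, 25 °C
Reagents that add atoms: none
Why: Trivalent manganese oxidises the enolised 2-methyl-3-oxo ester to the planar C4 radical, the opening of a manganese triacetate oxidative free-radical polyene cyclisation, the closest known reaction type. Ring A closes by 6-endo-trig attack of C4 on C5 of the (E)-C5=C10 alkene, and the tertiary C10 radical then closes ring B by 6-endo-trig attack on C9 of the (E)-C8=C9 alkene, forming the C9–C10 bond; each 5-exo alternative would have to build a quaternary centre at the disubstituted alkene carbon. The chair–chair transition state turns the two (E)-alkenes into the trans ring fusion (C5–H α, C10–CH3 β) and the equatorial C9 allyl group, and places the C4 ester axial, as is usual for 2-methylacetoacetates of this kind. The absolute sense is set at C4 by the 8-phenylmenthyl group, whose phenyl ring covers one face of the ester-conjugated radical so that C5 bonds to the open face; the minor diastereomer is separable at this stage. Divalent copper captures the tertiary C8 radical and removes a C17 hydrogen, which gives the less substituted C8=C17 methylene. The step needs facial selectivity at C4 and exocyclic termination: the first rests on the auxiliary, the second on the preference of the organocopper intermediate for the least hindered β-hydrogen.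

Step 7
Reactants: 9 bicyclic 3-oxo ester
Product: 10 (1R,2S,5R)-5-methyl-2-(2-phenylpropan-2-yl)cyclohexyl (1R,4aR,5S,8aR)-1,4a-dimethyl-6-methylidene-2-[2-(4-methylbenzenesulfonyl)hydrazinylidene]-5-(prop-2-en-1-yl)decahydronaphthalene-1-carboxylate
Conditions: TsNHNH2 (1.5 equiv), EtOH, 70 °C
Reagents that add atoms: 4-methylbenzenesulfonohydrazide, Cc1ccc(cc1)S(=O)(=O)NN
Why: Condensation of the only ketone with tosylhydrazide gives the tosylhydrazone, while the hindered ester and the alkenes are inert.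

Step 8
Reactants: 10 tosylhydrazone
Product: 11 (1R,2S,5R)-5-methyl-2-(2-phenylpropan-2-yl)cyclohexyl (1S,4aR,5S,8aR)-1,4a-dimethyl-6-methylidene-5-(prop-2-en-1-yl)decahydronaphthalene-1-carboxylate
Conditions: catecholborane (3 equiv), CHCl3, 0 °C to rt; then NaOAc·3H2O, reflux
Reagents that add atoms: none
Why: Tosylhydrazone reduction with catecholborane (a mild form of the Caglioti reaction) adds hydride to C=N, and acetate-induced loss of sulfinate and N2 leaves the C3 methylene under neutral conditions that spare the alkenes and the ester.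

Step 9
Reactants: 11 deoxygenated 8-phenylmenthyl ester
Product: 12 [(1S,4aR,5S,8aR)-1,4a-dimethyl-6-methylidene-5-(prop-2-en-1-yl)decahydronaphthalen-1-yl]methanol
Conditions: LiAlH4 (excess), THF, reflux; aq NaOH work-up
Reagents that add atoms: none
Why: LiAlH4 should reduce even the hindered axial ester to the neopentyl C19 alcohol and release the auxiliary 1 for recovery, while the isolated alkenes are untouched.

Step 10
Reactants: 12 C19 alcohol
Product: 14 (1S,4aR,5S,8aR)-1,4a-dimethyl-6-methylidene-5-(prop-2-en-1-yl)decahydronaphthalene-1-carboxylic acid, via C19 aldehyde 13 (not isolated)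
Conditions: CrO3, H2SO4, H2O, acetone, 0 °C
Reagents that add atoms: water, O (the new carboxyl oxygen enters through the aldehyde hydrate; chromium trioxide, O=[Cr](=O)=O, is the oxidant)
Why: Jones oxidation takes the primary alcohol through the aldehyde hydrate to the carboxylic acid, a conversion used for axial C19 carbinols that carry an exocyclic methylene.

Step 11
Reactants: 14 allyl acid
Product: 15 (1S,4aR,5R,7R,8aR)-7-hydroxy-1,4a-dimethyl-6-methylidene-5-(prop-2-en-1-yl)decahydronaphthalene-1-carboxylic acid (7α-OH, axial)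
Conditions: SeO2 (0.5 equiv), t-BuOOH (2 equiv), CH2Cl2, 0 °C to rt
Reagents that add atoms: tert-butyl hydroperoxide, CC(C)(C)OO (terminal oxidant; the oxygen is passed on through SeO2, O=[Se]=O)
Why: In this Riley allylic hydroxylation of the C8=C17 alkene the ene step removes the axial 7α-hydrogen from the α face (the β face is screened by the axial C10 methyl) and the [2,3]-shift returns oxygen to C7 on the same face, giving the axial (7R) alcohol with the methylene restored; the C7 methylene is preferred over the hindered C9 methine, and the monosubstituted allyl alkene reacts far more slowly.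

Step 12
Reactants: 15 7α-hydroxy acid
Product: 17 (1S,4aR,5R,7R,8aR)-7-acetoxy-1,4a-dimethyl-6-methylidene-5-(prop-2-en-1-yl)decahydronaphthalene-1-carboxylic acid, via mixed carboxylic acetic anhydride 16 (not isolated)
Conditions: Ac2O, pyridine, DMAP (cat.), rt; then H2O–pyridine
Reagents that add atoms: acetic anhydride, CC(=O)OC(C)=O
Why: DMAP-catalysed acylation esterifies the secondary allylic alcohol with retention at C7; the hindered C19 acid is acetylated to a mixed anhydride that aqueous pyridine hydrolyses back to the acid.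

Step 13
Reactants: 17 7α-acetoxy allyl acid
Product: 18 (1S,4aR,5R,7R,8aR)-7-acetoxy-1,4a-dimethyl-6-methylidene-5-[(2E)-3-methyl-4-oxobut-2-en-1-yl]decahydronaphthalene-1-carboxylic acid
Conditions: methacrolein (10 equiv), second-generation Hoveyda–Grubbs catalyst RuCl2(H2IMes)(=CH-C6H4-2-O-i-Pr) (5 mol %), CH2Cl2, 40 °C
Reagents that add atoms: methacrolein, C=C(C)C=O
Why: Olefin cross-metathesis of the terminal allyl alkene with excess methacrolein should give the trisubstituted (E)-enal under thermodynamic control, while the hindered 1,1-disubstituted C8=C17 alkene does not take part.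

Step 14
Reactants: 18 (E)-enal acid
Product: 19 (1S,4aR,5R,7R,8aR)-7-acetoxy-1,4a-dimethyl-6-methylidene-5-[(2E)-3-methylpenta-2,4-dien-1-yl]decahydronaphthalene-1-carboxylic acid (the target)
Conditions: Ph3PCH3Br (2.3 equiv), KN(SiMe3)2 (2.2 equiv), THF, 0 °C; then 18, −78 to 0 °C; dilute citric acid work-up
Reagents that add atoms: methyltriphenylphosphonium bromide, C[P+](c1ccccc1)(c1ccccc1)c1ccccc1.[Br-]
Why: Wittig methylenation of the aldehyde with the non-stabilised ylide (one equivalent is consumed by the carboxylic acid) installs C15 and completes the (E)-1,3-diene without changing the C12=C13 geometry or, at low temperature, the acetate.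

Compound list
1 | (−)-8-phenylmenthol, (1R,2S,5R)-5-methyl-2-(2-phenylpropan-2-yl)cyclohexan-1-ol | O[C@@H]1C[C@H](C)CC[C@H]1C(C)(C)c1ccccc1 | starting material
2 | ethyl 2-methyl-3-oxobutanoate | CCOC(=O)C(C)C(C)=O | starting material
3 | (−)-8-phenylmenthyl 2-methyl-3-oxobutanoate (both acyl C2 epimers) | CC(=O)C(C)C(=O)O[C@@H]1C[C@H](C)CC[C@H]1C(C)(C)c1ccccc1 | intermediate
4 | geranyl bromide, (2E)-1-bromo-3,7-dimethylocta-2,6-diene | CC(C)=CCC/C(C)=C/CBr | starting material
5 | (4E)-5,9-dimethyldeca-1,4,8-triene | CC(C)=CCC/C(C)=C/CC=C | intermediate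
6 | (2E,6E)-2,6-dimethyldeca-2,6,9-trien-1-ol | OC/C(C)=C/CC/C(C)=C/CC=C | intermediate
7 | (2E,6E)-1-bromo-2,6-dimethyldeca-2,6,9-triene | BrC/C(C)=C/CC/C(C)=C/CC=C | intermediate
8 | (−)-8-phenylmenthyl (6E,10E)-2,6,10-trimethyl-3-oxotetradeca-6,10,13-trienoate | C=CC/C=C(\C)CC/C=C(\C)CCC(=O)C(C)C(=O)O[C@@H]1C[C@H](C)CC[C@H]1C(C)(C)c1ccccc1 | intermediate
9 | (−)-8-phenylmenthyl (1R,4aR,5S,8aR)-1,4a-dimethyl-6-methylidene-2-oxo-5-(prop-2-en-1-yl)decahydronaphthalene-1-carboxylate | C=CC[C@H]1C(=C)CC[C@@H]2[C@]1(C)CCC(=O)[C@]2(C)C(=O)O[C@@H]3C[C@H](C)CC[C@H]3C(C)(C)c4ccccc4 | intermediate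
10 | tosylhydrazone of 9 at C3 | C=CC[C@H]1C(=C)CC[C@@H]2[C@]1(C)CCC(=NNS(=O)(=O)c3ccc(C)cc3)[C@]2(C)C(=O)O[C@@H]4C[C@H](C)CC[C@H]4C(C)(C)c5ccccc5 | intermediate
11 | (−)-8-phenylmenthyl (1S,4aR,5S,8aR)-1,4a-dimethyl-6-methylidene-5-(prop-2-en-1-yl)decahydronaphthalene-1-carboxylate | C=CC[C@H]1C(=C)CC[C@@H]2[C@]1(C)CCC[C@]2(C)C(=O)O[C@@H]3C[C@H](C)CC[C@H]3C(C)(C)c4ccccc4 | intermediate
12 | [(1S,4aR,5S,8aR)-1,4a-dimethyl-6-methylidene-5-(prop-2-en-1-yl)decahydronaphthalen-1-yl]methanol | C=CC[C@H]1C(=C)CC[C@@H]2[C@]1(C)CCC[C@]2(C)CO | intermediate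
13 | (1S,4aR,5S,8aR)-1,4a-dimethyl-6-methylidene-5-(prop-2-en-1-yl)decahydronaphthalene-1-carbaldehyde | C=CC[C@H]1C(=C)CC[C@@H]2[C@]1(C)CCC[C@]2(C)C=O | intermediate (not isolated)
14 | (1S,4aR,5S,8aR)-1,4a-dimethyl-6-methylidene-5-(prop-2-en-1-yl)decahydronaphthalene-1-carboxylic acid | C=CC[C@H]1C(=C)CC[C@@H]2[C@]1(C)CCC[C@]2(C)C(=O)O | intermediate
15 | (1S,4aR,5R,7R,8aR)-7-hydroxy-1,4a-dimethyl-6-methylidene-5-(prop-2-en-1-yl)decahydronaphthalene-1-carboxylic acid | C=CC[C@H]1C(=C)[C@H](O)C[C@@H]2[C@]1(C)CCC[C@]2(C)C(=O)O | intermediate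
16 | acetic (1S,4aR,5R,7R,8aR)-7-acetoxy-1,4a-dimethyl-6-methylidene-5-(prop-2-en-1-yl)decahydronaphthalene-1-carboxylic anhydride | C=CC[C@H]1C(=C)[C@H](OC(C)=O)C[C@@H]2[C@]1(C)CCC[C@]2(C)C(=O)OC(C)=O | intermediate (not isolated)
17 | (1S,4aR,5R,7R,8aR)-7-acetoxy-1,4a-dimethyl-6-methylidene-5-(prop-2-en-1-yl)decahydronaphthalene-1-carboxylic acid | C=CC[C@H]1C(=C)[C@H](OC(C)=O)C[C@@H]2[C@]1(C)CCC[C@]2(C)C(=O)O | intermediate
18 | (1S,4aR,5R,7R,8aR)-7-acetoxy-1,4a-dimethyl-6-methylidene-5-[(2E)-3-methyl-4-oxobut-2-en-1-yl]decahydronaphthalene-1-carboxylic acid | O=C/C(C)=C/C[C@H]1C(=C)[C@H](OC(C)=O)C[C@@H]2[C@]1(C)CCC[C@]2(C)C(=O)O | intermediate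
19 | (1S,4aR,5R,7R,8aR)-7-acetoxy-1,4a-dimethyl-6-methylidene-5-[(2E)-3-methylpenta-2,4-dien-1-yl]decahydronaphthalene-1-carboxylic acid | C=C/C(C)=C/C[C@H]1C(=C)[C@H](OC(C)=O)C[C@@H]2[C@]1(C)CCC[C@]2(C)C(=O)O | target

Total step count: 14. Longest linear sequence: 13 steps (4 to 19, steps 2–14).

Steps most likely to fail

Step 6. The auxiliary may discriminate the two faces of the non-chelated C4 radical too weakly (rotamers about the C4–ester bond are not fixed), and the copper-mediated termination may leak to endocyclic alkenes. The fallback sets out from 7 and comes back at 12. It uses chelation control and sets C4 afterwards by enolate alkylation. (+)-8-Phenylmenthol is acylated with 2,2,6-trimethyl-1,3-dioxin-4-one (xylene, 140 °C) to (1S,2R,5S)-8-phenylmenthyl 3-oxobutanoate F1. Dianion alkylation with 7 (NaH, n-BuLi, THF, 0 °C) gives the polyene 3-oxo ester lacking the C4 methyl group F2. Mn(OAc)3·2H2O, Cu(OAc)2·H2O and Yb(OTf)3 in CF3CH2OH at −5 °C cyclise it through the ytterbium-chelated dicarbonyl radical, whose geometry is fixed and whose open face is expected to lead to the same ring-fusion series, giving the bicyclic 3-oxo ester F3. K2CO3 and MeI in acetone methylate its enolate from the α face, away from the axial C10 methyl, to the 4α-methyl keto ester F4. Tosylhydrazide then gives the tosylhydrazone F5, catecholborane with NaOAc·3H2O gives the deoxygenated (+)-8-phenylmenthyl ester F6, and LiAlH4 gives 12.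

Step 7. Condensation at the C3 ketone, flanked by the quaternary C4 with its bulky ester, may be slow or incomplete, and forcing it may start cleavage of the β-keto ester. The fallback sets out from 9 and comes back at 11. NaBH4 (MeOH, 0 °C) reduces the ketone to the C3 alcohol F7 (either epimer serves). PhOC(S)Cl, pyridine and DMAP in CH2Cl2 give the phenyl thionocarbonate F8. Bu3SnH and AIBN in toluene at 100 °C (Barton–McCombie deoxygenation) give 11.

Step 11. Over-oxidation to the enone and incomplete control of the C7 configuration may erode the allylic hydroxylation. The fallback sets out from 14 and comes back at 17. The SeO2/t-BuOOH oxidation is driven on and the crude allylic alcohols are oxidised with Dess–Martin periodinane to the 7-oxo-8(17)-ene acid F9. Luche reduction (NaBH4, CeCl3·7H2O, MeOH, −78 °C) delivers hydride axially from the α face and gives the equatorial 7β-alcohol F10. A Mitsunobu reaction with acetic acid (PPh3, DIAD, AcOH in excess, toluene, 0 °C) inverts C7 and gives the acetate 17 directly, so that step 12 is not needed.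

Further compounds
F1 | step 6 | (1S,2R,5S)-5-methyl-2-(2-phenylpropan-2-yl)cyclohexyl 3-oxobutanoate | CC(=O)CC(=O)O[C@H]1C[C@@H](C)CC[C@@H]1C(C)(C)c1ccccc1
F2 | step 6 | (+)-8-phenylmenthyl (6E,10E)-6,10-dimethyl-3-oxotetradeca-6,10,13-trienoate | C=CC/C=C(\C)CC/C=C(\C)CCC(=O)CC(=O)O[C@H]1C[C@@H](C)CC[C@@H]1C(C)(C)c1ccccc1
F3 | step 6 | (+)-8-phenylmenthyl (4aS,5S,8aS)-4a-methyl-6-methylidene-2-oxo-5-(prop-2-en-1-yl)decahydronaphthalene-1-carboxylate (C1 epimers and enol) | C=CC[C@H]1C(=C)CC[C@@H]2[C@]1(C)CCC(=O)C2C(=O)O[C@H]3C[C@@H](C)CC[C@@H]3C(C)(C)c4ccccc4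
F4 | step 6 | (+)-8-phenylmenthyl (1R,4aR,5S,8aR)-1,4a-dimethyl-6-methylidene-2-oxo-5-(prop-2-en-1-yl)decahydronaphthalene-1-carboxylate | C=CC[C@H]1C(=C)CC[C@@H]2[C@]1(C)CCC(=O)[C@]2(C)C(=O)O[C@H]3C[C@@H](C)CC[C@@H]3C(C)(C)c4ccccc4
F5 | step 6 | tosylhydrazone of F4 at C3 | C=CC[C@H]1C(=C)CC[C@@H]2[C@]1(C)CCC(=NNS(=O)(=O)c3ccc(C)cc3)[C@]2(C)C(=O)O[C@H]4C[C@@H](C)CC[C@@H]4C(C)(C)c5ccccc5
F6 | step 6 | (+)-8-phenylmenthyl (1S,4aR,5S,8aR)-1,4a-dimethyl-6-methylidene-5-(prop-2-en-1-yl)decahydronaphthalene-1-carboxylate | C=CC[C@H]1C(=C)CC[C@@H]2[C@]1(C)CCC[C@]2(C)C(=O)O[C@H]3C[C@@H](C)CC[C@@H]3C(C)(C)c4ccccc4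
F7 | step 7 | (−)-8-phenylmenthyl (1R,4aR,5S,8aR)-2-hydroxy-1,4a-dimethyl-6-methylidene-5-(prop-2-en-1-yl)decahydronaphthalene-1-carboxylate (either C2 epimer) | C=CC[C@H]1C(=C)CC[C@@H]2[C@]1(C)CCC(O)[C@]2(C)C(=O)O[C@@H]3C[C@H](C)CC[C@H]3C(C)(C)c4ccccc4
F8 | step 7 | O-phenyl thionocarbonate of F7 | C=CC[C@H]1C(=C)CC[C@@H]2[C@]1(C)CCC(OC(=S)Oc3ccccc3)[C@]2(C)C(=O)O[C@@H]4C[C@H](C)CC[C@H]4C(C)(C)c5ccccc5
F9 | step 11 | (1S,4aR,5R,8aR)-1,4a-dimethyl-6-methylidene-7-oxo-5-(prop-2-en-1-yl)decahydronaphthalene-1-carboxylic acid | C=CC[C@H]1C(=C)C(=O)C[C@@H]2[C@]1(C)CCC[C@]2(C)C(=O)O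
F10 | step 11 | (1S,4aR,5R,7S,8aR)-7-hydroxy-1,4a-dimethyl-6-methylidene-5-(prop-2-en-1-yl)decahydronaphthalene-1-carboxylic acid (7β-OH) | C=CC[C@H]1C(=C)[C@@H](O)C[C@@H]2[C@]1(C)CCC[C@]2(C)C(=O)O
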